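The plan rests on opening ring A, the 2,2-dimethyl-2H-pyran, at C4–C4a and O1–C2. This exposes commercial 2',4'-dihydroxy-6'-methoxyacetophenone and a tetrasubstituted enal whose α-carbon (future C3) already bears the stereocentre C* and ring B. The feature exploited is that C4a is flanked by C8a–O1 and by the C5 hydroxyl. That hydroxyl is chelated to the C6 acetyl, so the hydrogen bond directs both new bonds. In one operation, condensation to an ortho-quinone methide and oxa-6π closure couple the halves, build ring A and finish the synthesis without protecting groups. C* is set earlier by CuH conjugate reduction, and the isopropylidene group is added at the ester stage.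

Key step: step 8

Labels: ring A = O1, C2, C3, C4, C4a, C5–C8, C8a. Ring B atoms are primed. C* = CH(CH3). Ar = 5,7-dimethoxy-2,2-dimethyl-2H-chromen-6-yl. Acetophenone positions carry primes (C3', C5').

Assumption: the ligand hand in step 3, (S)-p-tol-BINAP for the (E)-enoate, is assigned by analogy with simple (E)-3-arylbut-2-enoates. It is to be verified on the first batch, and the mirror-image ligand serves equally if the sense is opposite.

Remark: the spatial arrangement at C* does not change after step 3. Its descriptor reads R in 16, 18, F1 and F4 and S elsewhere, only because the CIP rank of the neighbouring carbon changes.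

Step 1
Reactants: 1 4-bromo-3,5-dimethoxyphenol; 2 3-methylbut-2-enal
Product: 5 6-bromo-5,7-dimethoxy-2,2-dimethyl-2H-chromene, via benzodioxaborinine 3 (not isolated), via ortho-quinone methide 4 (not isolated)
Conditions: PhB(OH)2 (1.0 equiv), AcOH, toluene, reflux, azeotropic water removal
Reagents that add atoms: none
Why: Phenylboronic acid-templated ortho-hydroxyalkylation, thermal loss of the boronic acid and oxa-6π electrocyclisation is the known chromene synthesis for monohydric phenols, which lack the second hydroxyl that amine-salt catalysis relies on, and the two ortho positions of 1 are equivalent so only one regioisomer can form.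

Step 2
Reactants: 5 6-bromo-5,7-dimethoxy-2,2-dimethyl-2H-chromene; 6 ethyl but-2-ynoate
Product: 10 ethyl (E)-3-Ar-but-2-enoate, via aryl Grignard reagent 7 (not isolated), via arylcopper 8 (not isolated), via alkenylcopper 9 (not isolated)
Conditions: Mg, THF, reflux; CuBr·SMe2 (1.0 equiv), THF/Me2S, −40 °C; 6, −78 → −40 °C; sat. aq NH4Cl, −78 °C → rt
Reagents that add atoms: none
Why: Grignard formation, transmetalation to copper and low-temperature syn-carbocupration of the ynoate, followed by protonation with retention, is the standard entry to (E)-3-arylbut-2-enoates and places the aryl group on the β-carbon.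

Step 3
Reactants: 10 ethyl (E)-3-Ar-but-2-enoate
Product: 11 ethyl (3S)-3-Ar-butanoate
Conditions: Cu(OAc)2 (5 mol %), (S)-p-tol-BINAP (5.5 mol %), (EtO)2MeSiH (2 equiv), t-BuOH (2 equiv), toluene, 0 °C → rt
Reagents that add atoms: none
Why: Asymmetric CuH conjugate reduction of a geometrically pure β-aryl-β-methyl enoate delivers hydride to one face of the β-carbon under control of the chiral bisphosphine and so sets C*, while the unactivated, hindered chromene alkene should be far slower to hydrocuprate than the enoate.

Step 4
Reactants: 11 ethyl (3S)-3-Ar-butanoate; 12 acetone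
Product: 14 ethyl (3S)-3-Ar-2-(2-hydroxypropan-2-yl)butanoate (both C2 epimers), via lithium enolate 13 (not isolated)
Conditions: LiN(i-Pr)2 (1.1 equiv), THF, −78 °C; 12 (3 equiv), −78 °C; sat. aq NH4Cl, −78 °C
Reagents that add atoms: none
Why: Directed aldol addition of a preformed lithium ester enolate to acetone avoids the self-condensation and reversed donor/acceptor roles of an aldehyde–acetone crossed aldol, leaves the β-positioned C* untouched, and needs no control at C2 because that centre is erased in step 5.

Step 5
Reactants: 14 ethyl (3S)-3-Ar-2-(2-hydroxypropan-2-yl)butanoate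
Product: 16 ethyl 2-[(1R)-1-Ar-ethyl]-3-methylbut-2-enoate, via tertiary mesylate 15 (not isolated)
Conditions: MsCl (2 equiv), Et3N (4 equiv), DMAP (cat.), CH2Cl2, 0 °C → rt; DBU (2 equiv), rt → 40 °C
Reagents that add atoms: none
Why: Mesylation of the tertiary alcohol through sulfene and base-induced β-elimination of the acidified α-hydrogen (E1cB-like, with DBU able to bring any isopropenyl isomer back into conjugation through the dienolate) should give the conjugated ester, and no E/Z question arises because the new alkene carbon bears two methyl groups.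

Step 6
Reactants: 16 ethyl 2-[(1R)-1-Ar-ethyl]-3-methylbut-2-enoate
Product: 17 2-[(1S)-1-Ar-ethyl]-3-methylbut-2-en-1-ol
Conditions: i-Bu2AlH (2.5 equiv), CH2Cl2, −78 → 0 °C; aq potassium sodium tartrate
Reagents that add atoms: none
Why: 1,2-Reduction of a conjugated ester to the allylic alcohol with i-Bu2AlH is routine and leaves the aryl ethers, both alkenes and C* untouched.

Step 7
Reactants: 17 2-[(1S)-1-Ar-ethyl]-3-methylbut-2-en-1-ol
Product: 18 2-[(1R)-1-Ar-ethyl]-3-methylbut-2-enal
Conditions: MnO2 (20 equiv), CH2Cl2, rt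
Reagents that add atoms: none
Why: MnO2 oxidation is selective for allylic alcohols, stops at the aldehyde and is neutral, so neither the acid-sensitive ring B chromene nor C*, whose hydrogen sits on the α-substituent and cannot enolise, should be affected.

Step 8
Reactants: 18 2-[(1R)-1-Ar-ethyl]-3-methylbut-2-enal; 19 2',4'-dihydroxy-6'-methoxyacetophenone
Product: 23 CNP0303487.1, via enimine 20 (not isolated), via benzylic amine 21 (not isolated), via ortho-quinone methide 22 (not isolated)
Conditions: ethylenediammonium diacetate (0.5 equiv), 19 (1.5 equiv), 4 Å MS, xylene, reflux (about 140 °C)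
Reagents that add atoms: none
Why: The primary ammonium acetate converts hindered enal 18 into enimine 20, whose protonated form is attacked by C3' of 19 to forge C4–C4a in 21, and loss of ethylenediamine gives ortho-quinone methide 22, a 1-oxatriene. Ring A then closes by thermal disrotatory oxa-6π electrocyclisation, which forms O1–C2, gives the six-membered pyran and restores the arene as the driving force. The closest known reaction type is the amine-salt or pyridine mediated Knoevenagel/electrocyclisation of resorcinols and 2,4-dihydroxyacetophenones with 3-methylbut-2-enal or citral; because 18 is fully substituted, a primary amine catalyst, a higher loading, water removal and a higher temperature are planned. No stereocentre is created, since C2 bears two methyl groups, and C* is only carried through, because its hydrogen lies off the iminium/dienamine conjugation path and no sigmatropic hydrogen shift of 22 can reach it. Two selectivities are needed, C–C bonding at C3' and not C5' and closure through the 4'-oxygen and not the 2'-oxygen, and both come from the acetyl–2'-OH hydrogen bond, which localises the nucleophilic enol on C3'=C4' and keeps the 2'-oxygen engaged. The bulky C3 substituent favours the s-cis oxatriene rotamer needed for closure, and a second annulation is excluded because the remaining hydroxyl has no free ortho carbon.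

Compound list
1 | 4-bromo-3,5-dimethoxyphenol | COc1cc(O)cc(OC)c1Br | starting material
2 | 3-methylbut-2-enal | CC(C)=CC=O | starting material
3 | 6-bromo-5,7-dimethoxy-4-(2-methylprop-1-enyl)-2-phenyl-4H-1,3,2-benzodioxaborinine (racemic) | COc1cc2OB(c3ccccc3)OC(C=C(C)C)c2c(OC)c1Br | intermediate
4 | 4-bromo-3,5-dimethoxy-6-(3-methylbut-2-en-1-ylidene)cyclohexa-2,4-dien-1-one | COC1=CC(=O)C(=CC=C(C)C)C(OC)=C1Br | intermediate
5 | 6-bromo-5,7-dimethoxy-2,2-dimethyl-2H-chromene | COc1cc2c(c(OC)c1Br)C=CC(C)(C)O2 | intermediate
6 | ethyl but-2-ynoate | CCOC(=O)C#CC | starting material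
7 | (5,7-dimethoxy-2,2-dimethyl-2H-chromen-6-yl)magnesium bromide | COc1cc2c(c(OC)c1[Mg]Br)C=CC(C)(C)O2 | intermediate
8 | (5,7-dimethoxy-2,2-dimethyl-2H-chromen-6-yl)copper | COc1cc2c(c(OC)c1[Cu])C=CC(C)(C)O2 | intermediate
9 | ethyl 2-cuprio-3-Ar-but-2-enoate (Ar and Cu cis) | CCOC(=O)/C([Cu])=C(\C)c1c(OC)cc2c(c1OC)C=CC(C)(C)O2 | intermediate
10 | ethyl (E)-3-Ar-but-2-enoate | CCOC(=O)/C=C(\C)c1c(OC)cc2c(c1OC)C=CC(C)(C)O2 | intermediate
11 | ethyl (3S)-3-Ar-butanoate | CCOC(=O)C[C@H](C)c1c(OC)cc2c(c1OC)C=CC(C)(C)O2 | intermediate
12 | acetone | CC(C)=O | starting material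
13 | lithium enolate of 11 | [Li+].CCOC([O-])=C[C@H](C)c1c(OC)cc2c(c1OC)C=CC(C)(C)O2 | intermediate
14 | ethyl (3S)-3-Ar-2-(2-hydroxypropan-2-yl)butanoate (both C2 epimers) | CCOC(=O)C([C@H](C)c1c(OC)cc2c(c1OC)C=CC(C)(C)O2)C(C)(C)O | intermediate
15 | ethyl (3S)-3-Ar-2-[2-(methylsulfonyloxy)propan-2-yl]butanoate | CCOC(=O)C([C@H](C)c1c(OC)cc2c(c1OC)C=CC(C)(C)O2)C(C)(C)OS(C)(=O)=O | intermediate
16 | ethyl 2-[(1R)-1-Ar-ethyl]-3-methylbut-2-enoate | CCOC(=O)C(=C(C)C)[C@H](C)c1c(OC)cc2c(c1OC)C=CC(C)(C)O2 | intermediate
17 | 2-[(1S)-1-Ar-ethyl]-3-methylbut-2-en-1-ol | OCC(=C(C)C)[C@H](C)c1c(OC)cc2c(c1OC)C=CC(C)(C)O2 | intermediate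
18 | 2-[(1R)-1-Ar-ethyl]-3-methylbut-2-enal (2-isopropylidene-3-arylbutanal, C* arranged as in 23) | O=CC(=C(C)C)[C@H](C)c1c(OC)cc2c(c1OC)C=CC(C)(C)O2 | intermediate
19 | 2',4'-dihydroxy-6'-methoxyacetophenone | CC(=O)c1c(O)cc(O)cc1OC | starting material
20 | N-(2-aminoethyl) imine of 18 | NCCN=CC(=C(C)C)[C@H](C)c1c(OC)cc2c(c1OC)C=CC(C)(C)O2 | intermediate
21 | 1-(3-{1-[(2-aminoethyl)amino]-2-[(1S)-1-Ar-ethyl]-3-methylbut-2-en-1-yl}-2,4-dihydroxy-6-methoxyphenyl)ethan-1-one (both epimers at the new benzylic carbon) | CC(=O)c1c(O)c(C(NCCN)C(=C(C)C)[C@H](C)c2c(OC)cc3c(c2OC)C=CC(C)(C)O3)c(O)cc1OC | intermediate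
22 | 4-acetyl-5-hydroxy-3-methoxy-6-{2-[(1S)-1-Ar-ethyl]-3-methylbut-2-en-1-ylidene}cyclohexa-2,4-dien-1-one | CC(=O)C1=C(O)C(=CC(=C(C)C)[C@H](C)c2c(OC)cc3c(c2OC)C=CC(C)(C)O3)C(=O)C=C1OC | intermediate
23 | 1-{3-[(1S)-1-(5,7-dimethoxy-2,2-dimethyl-2H-chromen-6-yl)ethyl]-5-hydroxy-7-methoxy-2,2-dimethyl-2H-chromen-6-yl}ethan-1-one (CNP0303487.1) | COc1cc2c(c(O)c1C(C)=O)C=C([C@H](C)c1c(OC)cc3c(c1OC)C=CC(C)(C)O3)C(C)(C)O2 | target

Total step count: 8
Longest linear sequence: 8 (1 → 5 → 10 → 11 → 14 → 16 → 17 → 18 → 23)

Steps most likely to fail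

Step 8.
- **What may go wrong:** Imine formation and C–C bonding at the crowded formyl carbon may be too slow. Attack through C5' or closure through the chelated oxygen may compete. The ortho-quinone methide may leak away by a 1,7-hydrogen shift from a methyl group.
- **Fallback:** It sets out from 17 and 19 and comes back at 23 through the same 22, replacing condensation by allylation and dehydrogenation. An Appel reaction on 17 (CBr4, PPh3, CH2Cl2, 0 °C) gives the allylic bromide F1. Nuclear C-allylation of 19 at C3' (KOH, MeOH/H2O, 0 °C → rt, as in the C-prenylation of acylphloroglucinols) gives the 3'-allylated acetophenone F2.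
- **Last stage:** DDQ (1.1 equiv, benzene, 80 °C) abstracts hydride from the new benzylic CH2, which is the known cyclodehydrogenation of ortho-prenylphenols. The C*–H bond should be a poor hydride donor, because the two ortho methoxy groups hold it near the plane of ring B.

Step 5.
- **What may go wrong:** A methyl proton may be lost instead of the shielded α-proton, which misplaces the double bond. Retro-aldol cleavage may occur before the alcohol is activated.
- **Fallback:** It sets out from 11 and comes back at 16, fixing the alkene position by cross-coupling. Enolate 13 (LiN(i-Pr)2, 2.2 equiv) is acylated with N-methoxy-N-methylacetamide in a crossed Claisen condensation to give the β-keto ester F3. NaH then Tf2O (THF, 0 °C) gives the enol triflate F4.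
- **Last stage:** Iron-catalysed methylation (MeMgBr, Fe(acac)3 cat., THF/NMP, −30 °C) replaces the triflate by methyl. The geometry of F4 is irrelevant because both β-substituents end up as methyl.

Step 3.
- **What may go wrong:** Hydride delivery to a β-carbon screened by the twisted di-ortho-methoxyaryl group may be sluggish. Facial selectivity may be eroded, and slow hydrocupration of the ring B alkene may compete.
- **Fallback:** It sets out from 5 (as Grignard reagent 7) and comes back at 11, bypassing 10 and using auxiliary control. (R)-4-Phenyloxazolidin-2-one is acylated (n-BuLi, (E)-but-2-enoyl chloride, THF, −78 °C) to give the N-crotonyl imide F5. Reagent 7 with CuBr·SMe2 (THF/Me2S, −20 °C) adds to the chelated s-cis enoyl imide from the face opposite the phenyl group to give the conjugate adduct F6.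
- **Last stage:** Ethanolysis (NaOEt, EtOH, 0 °C) releases 11 and the auxiliary.

Further compounds
F1 | step 8 | 6-[(2R)-3-(bromomethyl)-4-methylpent-3-en-2-yl]-5,7-dimethoxy-2,2-dimethyl-2H-chromene | BrCC(=C(C)C)[C@H](C)c1c(OC)cc2c(c1OC)C=CC(C)(C)O2
F2 | step 8 | 1-(3-{2-[(1S)-1-Ar-ethyl]-3-methylbut-2-en-1-yl}-2,4-dihydroxy-6-methoxyphenyl)ethan-1-one | CC(=O)c1c(O)c(CC(=C(C)C)[C@H](C)c2c(OC)cc3c(c2OC)C=CC(C)(C)O3)c(O)cc1OC
F3 | step 5 | ethyl (3S)-2-acetyl-3-Ar-butanoate (both C2 epimers) | CCOC(=O)C(C(C)=O)[C@H](C)c1c(OC)cc2c(c1OC)C=CC(C)(C)O2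
F4 | step 5 | ethyl 2-[(1R)-1-Ar-ethyl]-3-(trifluoromethylsulfonyloxy)but-2-enoate (either alkene geometry) | CCOC(=O)C(=C(C)OS(=O)(=O)C(F)(F)F)[C@H](C)c1c(OC)cc2c(c1OC)C=CC(C)(C)O2
F5 | step 3 | (4R)-3-[(E)-but-2-enoyl]-4-phenyl-1,3-oxazolidin-2-one | C/C=C/C(=O)N1[C@H](c2ccccc2)COC1=O
F6 | step 3 | (4R)-3-[(3S)-3-Ar-butanoyl]-4-phenyl-1,3-oxazolidin-2-one | O=C(C[C@H](C)c1c(OC)cc2c(c1OC)C=CC(C)(C)O2)N1[C@H](c2ccccc2)COC1=O
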